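**Strategy.** Everything rests on cutting the target back to an achiral p-quinol. With the ring numbered C1 (CHOBz beside the quaternary carbon), C2=C3, C4 (CHOBz), C5 (CHOH), C6 (quaternary) and C7 (CH2OH), a latent mirror plane runs through C6, O6, C7 and C3, and O5 is cis to O6. The key step exploits exactly this: under a chiral phosphoric acid the tertiary hydroxyl of 4-hydroxy-4-(silyloxymethyl)cyclohexa-2,5-dienone picks up acetaldehyde and delivers oxygen to C5 of one enantiotopic enone, setting C5 and C6 and masking the cis-diol as a fused dioxolane in one operation. The untouched enone is then turned into a 1,3-diene for anti singlet-oxygen 1,4-dioxygenation at C1 and C4.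

Key step: step 3

Remark on labels: all intermediates keep the ring labels C1–C7 of the target; β is the face of the carbocycle that carries O5 and O6, α the face that carries C7.

Catalyst: the phosphoric acid enantiomer is chosen to favour the enone arm that leads to the (3aS,7aS) acetal 6; the two enantiomers of the acid are equally available.

Step 1
Reactants: 1 4-(hydroxymethyl)phenol
Product: 2 4-[(tert-butyldimethylsilyloxy)methyl]phenol
Conditions: TBSCl (1.05 equiv), imidazole (2.2 equiv), DMF, 0 °C
Reagents that add atoms: tert-butyldimethylsilyl chloride (TBSCl), CC(C)(C)[Si](C)(C)Cl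
Why: Imidazole-mediated silyl ether formation is chemoselective here because the primary benzylic alcohol is silylated faster than the un-ionised, less nucleophilic phenol, so one equivalent of silyl chloride at 0 °C should give the mono-ether.

Step 2
Reactants: 2 4-[(tert-butyldimethylsilyloxy)methyl]phenol
Product: 3 4-[(tert-butyldimethylsilyloxy)methyl]-4-hydroxycyclohexa-2,5-dien-1-one (achiral p-quinol)
Conditions: PhI(OAc)2 (1.2 equiv), MeCN/H2O 4:1, 0 °C
Reagents that add atoms: water, O
Why: Oxidative dearomatization of a para-alkylphenol with a hypervalent iodine diacetate: the aryloxy-iodane collapses to a phenoxenium-type species that water traps at the para carbon, and the silyl ether tolerates the acetic acid released.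

Step 3
Reactants: 3 4-[(tert-butyldimethylsilyloxy)methyl]-4-hydroxycyclohexa-2,5-dien-1-one; 4 acetaldehyde
Product: 6 (2R,3aS,7aS)-7a-[(tert-butyldimethylsilyloxy)methyl]-2-methyl-3a,7a-dihydro-1,3-benzodioxol-5(4H)-one (cis-fused ethylidene acetal enone; methyl exo), via acetaldehyde hemiacetal 5 (not isolated)
Conditions: MeCHO (5 equiv), 3,3'-bis(2,4,6-triisopropylphenyl)-1,1'-binaphthyl-2,2'-diyl hydrogen phosphate (5 mol %, whichever enantiomer leads to the 3aS,7aS acetal), 4 Å MS, ClCH2CH2Cl, sealed vessel, 25–40 °C
Reagents that add atoms: acetaldehyde (4), CC=O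
Why: The phosphoric acid catalyses reversible addition of the only free hydroxyl, the tertiary C6–OH, to acetaldehyde, and the hemiacetal OH then adds to C5 of one dienone arm (intramolecular oxa-Michael addition) while the catalyst bridges the hemiacetal O–H and the C3 carbonyl by hydrogen bonds. The closest known reaction type is the chiral-phosphoric-acid-catalysed acetalization/oxa-Michael desymmetrization of p-quinols and p-peroxyquinols with aldehydes. The 1,3-dioxolane closes 5-exo-trig, C5 being the attacked trigonal carbon and C4 lying outside the new ring. C5 and C6 are set together by the catalyst's choice between the two enantiotopic enones (C6 becomes stereogenic because its two vinyl arms are differentiated), the cis ring fusion follows from the two-atom tether that can only reach the face of O6, and the acetal carbon is set under dynamic control because the hemiacetal epimers interconvert and the one placing methyl on the convex, exo face cyclizes. The step needs enantiotopic-group selection and a single addition: the mirror symmetry of 3 leaves the chiral acid as the only discriminating element, silylation of O7 leaves O6 as the only hydroxyl able to carry the tether, and the one hemiacetal oxygen is consumed in the ring closure so the second enone stays intact.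

Step 4
Reactants: 6 cis-fused ethylidene acetal enone
Product: 7 (2R,3aS,7aS)-7a-[(tert-butyldimethylsilyloxy)methyl]-2-methyl-3a,4,5,7a-tetrahydro-1,3-benzodioxol-5-ol (allylic alcohol; mixture of epimers at the carbinol carbon C3, both used)
Conditions: NaBH4, CeCl3·7H2O, MeOH, −78 °C
Reagents that add atoms: none
Why: Luche reduction delivers hydride 1,2 to the C3 carbonyl without conjugate reduction or base-induced retro-oxa-Michael opening, and the C3 configuration is irrelevant because C3 becomes sp2 in step 5.

Step 5
Reactants: 7 allylic alcohol
Product: 8 (2R,3aS,7aS)-7a-[(tert-butyldimethylsilyloxy)methyl]-2-methyl-3a,7a-dihydro-1,3-benzodioxole (C1=C2–C3=C4 diene)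
Conditions: Martin sulfurane Ph2S[OC(CF3)2Ph]2 (1.5 equiv), CH2Cl2, 0 °C to rt; used without storage
Reagents that add atoms: none
Why: Martin sulfurane dehydration: the C3 alkoxysulfonium intermediate can lose a proton only from C4 (C2 is vinylic), so elimination under neutral, cold conditions should give the conjugated diene without the acid or heat that would aromatize or dimerize it.

Step 6
Reactants: 8 diene
Product: 10 (2R,3aS,4R,7S,7aR)-7a-[(tert-butyldimethylsilyloxy)methyl]-2-methyl-3a,4,7,7a-tetrahydro-1,3-benzodioxole-4,7-diol (C1-OH and C4-OH both α), via endoperoxide 9 (not isolated)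
Conditions: O2, 5,10,15,20-tetraphenylporphyrin (cat.), visible light, CH2Cl2, −78 °C; then thiourea, MeOH, rt
Reagents that add atoms: dioxygen, O=O
Why: A singlet-oxygen [4+2] cycloaddition (photooxygenation) across C1–C4, which by analogy with acetal-protected arene cis-dihydrodiols should occur on the α face away from the two allylic acetal oxygens and so sets C1 and C4 cis to each other and trans to O5/O6, is followed in the same flask by thiourea reduction of the O–O bond with both C–O bonds retained.

Step 7
Reactants: 10 diol
Product: 11 (2R,3aS,4R,7S,7aR)-7a-[(tert-butyldimethylsilyloxy)methyl]-2-methyl-3a,4,7,7a-tetrahydro-1,3-benzodioxole-4,7-diyl dibenzoate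
Conditions: BzCl (3 equiv), DMAP (0.2 equiv), pyridine, 0 °C to rt
Reagents that add atoms: benzoyl chloride, O=C(Cl)c1ccccc1
Why: DMAP-catalysed acylation (nucleophilic catalysis) esterifies the two secondary allylic alcohols, which are the only free hydroxyls in 10, and touches no stereocentre.

Step 8
Reactants: 11 dibenzoate
Product: 12 5,6-dihydroxy-6-(hydroxymethyl)cyclohex-2-ene-1,4-diyl dibenzoate, (1S,4R,5S,6S) with the ring labels used here (target)
Conditions: TFA/H2O 9:1, 0 °C to rt
Reagents that add atoms: none
Why: Global acidic deprotection: aqueous trifluoroacetic acid hydrolyses the ethylidene acetal through its oxocarbenium ion and cleaves the primary silyl ether, while the benzoates are stable to acid and, with no base present, should not migrate to the liberated hydroxyls.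

**Compound list**

1 | 4-(hydroxymethyl)phenol | OCc1ccc(O)cc1 | starting material
2 | 4-[(tert-butyldimethylsilyloxy)methyl]phenol | CC(C)(C)[Si](C)(C)OCc1ccc(O)cc1 | intermediate
3 | 4-[(tert-butyldimethylsilyloxy)methyl]-4-hydroxycyclohexa-2,5-dien-1-one | O=C1C=CC(O)(CO[Si](C)(C)C(C)(C)C)C=C1 | intermediate
4 | acetaldehyde | CC=O | starting material
5 | 4-[(tert-butyldimethylsilyloxy)methyl]-4-(1-hydroxyethoxy)cyclohexa-2,5-dien-1-one (hemiacetal, interconverting epimers) | CC(O)OC1(CO[Si](C)(C)C(C)(C)C)C=CC(=O)C=C1 | intermediate (not isolated)
6 | (2R,3aS,7aS)-7a-[(tert-butyldimethylsilyloxy)methyl]-2-methyl-3a,7a-dihydro-1,3-benzodioxol-5(4H)-one | C1=CC(=O)C[C@H](O[C@H]2C)[C@@]1(O2)CO[Si](C)(C)C(C)(C)C | intermediate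
7 | (2R,3aS,7aS)-7a-[(tert-butyldimethylsilyloxy)methyl]-2-methyl-3a,4,5,7a-tetrahydro-1,3-benzodioxol-5-ol, epimers at the carbinol carbon | C1=CC(O)C[C@H](O[C@H]2C)[C@@]1(O2)CO[Si](C)(C)C(C)(C)C | intermediate
8 | (2R,3aS,7aS)-7a-[(tert-butyldimethylsilyloxy)methyl]-2-methyl-3a,7a-dihydro-1,3-benzodioxole | C1=CC=C[C@H](O[C@H]2C)[C@@]1(O2)CO[Si](C)(C)C(C)(C)C | intermediate
9 | endoperoxide of 8: C1–O–O–C4 bridge on the α face (anti to the dioxolane oxygens), C2=C3 alkene | O3[C@H]1C=C[C@@H](O3)[C@H](O[C@H]2C)[C@@]1(O2)CO[Si](C)(C)C(C)(C)C | intermediate (not isolated)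
10 | (2R,3aS,4R,7S,7aR)-7a-[(tert-butyldimethylsilyloxy)methyl]-2-methyl-3a,4,7,7a-tetrahydro-1,3-benzodioxole-4,7-diol | O[C@H]1C=C[C@@H](O)[C@H](O[C@H]2C)[C@@]1(O2)CO[Si](C)(C)C(C)(C)C | intermediate
11 | (2R,3aS,4R,7S,7aR)-7a-[(tert-butyldimethylsilyloxy)methyl]-2-methyl-3a,4,7,7a-tetrahydro-1,3-benzodioxole-4,7-diyl dibenzoate | O=C(O[C@H]1C=C[C@@H](OC(=O)c3ccccc3)[C@H](O[C@H]2C)[C@@]1(O2)CO[Si](C)(C)C(C)(C)C)c4ccccc4 | intermediate
12 | 5,6-dihydroxy-6-(hydroxymethyl)cyclohex-2-ene-1,4-diyl dibenzoate, (1S,4R,5S,6S) with the ring labels used here | O=C(O[C@H]1C=C[C@@H](OC(=O)c2ccccc2)[C@H](O)[C@@]1(O)CO)c1ccccc1 | target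

**Step count.** Total: 8 steps. Longest linear sequence: 8 steps (1 to 12); acetaldehyde 4 enters in step 3.

**Steps most likely to fail**

Step 3. The two enantiotopic enones may be poorly discriminated, hemiacetal formation at the hindered tertiary hydroxyl may be slow, or acid-catalysed reversal of the oxa-Michael addition may erode the enantiomeric purity. The fallback sets out from 3 and returns at 6, and replaces the acetal tether by a boron tether. Phenylboronic acid and a cinchona-derived bifunctional amine–thiourea (1-[3,5-bis(trifluoromethyl)phenyl]-3-[(8α,9S)-6'-methoxycinchonan-9-yl]thiourea or its quinidine-derived pseudoenantiomer, 4 Å MS, CH2Cl2) should form the boronic hemiester at O6. Its B–OH oxygen then adds to C5 in the known oxa-Michael addition of γ-hydroxy enones, giving the cis-fused cyclic phenylboronate F1. Transesterification with pinacol should release the cis-diol enone F2 without the alkaline peroxide that would epoxidize the enone. Acetalization of F2 with 1,1-dimethoxyethane and pyridinium p-toluenesulfonate should then give 6 as the thermodynamically favoured exo-methyl acetal.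

Step 8. The robust ethylidene dioxolane may be cleaved incompletely under acid mild enough to avoid benzoate migration (O4 to O5, O1 to O7) or ionization of the allylic esters. The fallback sets out from 11 and returns at 12, and is staged and non-hydrolytic. HF·pyridine in THF/pyridine should first remove the silyl group to give the primary alcohol F4. Transthioacetalization of F4 with propane-1,3-dithiol and BF3·OEt2 in CH2Cl2 at −20 to 0 °C should then transfer the ethylidene unit to sulfur and release the target 12.

Step 5. The activated allylic alcohol may ionize and give allylic substitution or transposition instead of clean β-elimination, and the diene may be lost by aromatization or Diels–Alder dimerization during isolation. The fallback sets out from 7 and returns at 8. Acetylation (Ac2O, DMAP, pyridine) should give the allylic acetate F3. Elimination catalysed by zerovalent palladium (Pd(PPh3)4, Et3N, THF, 60 °C) should then ionize F3 to the η3-allyl complex over C1–C3, and β-hydride loss from C4, the only position bearing a β-hydrogen, should give diene 8.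

**Further compounds**

F1 | step 3 | (3aS,7aS)-7a-[(tert-butyldimethylsilyloxy)methyl]-2-phenyl-3a,7a-dihydro-1,3,2-benzodioxaborol-5(4H)-one | C1=CC(=O)C[C@H](OB2c3ccccc3)[C@@]1(O2)CO[Si](C)(C)C(C)(C)C
F2 | step 3 | (4S,5S)-4-[(tert-butyldimethylsilyloxy)methyl]-4,5-dihydroxycyclohex-2-en-1-one | C1=CC(=O)C[C@H](O)[C@@]1(O)CO[Si](C)(C)C(C)(C)C
F3 | step 5 | (2R,3aS,7aS)-7a-[(tert-butyldimethylsilyloxy)methyl]-2-methyl-3a,4,5,7a-tetrahydro-1,3-benzodioxol-5-yl acetate, epimers at the acetoxy carbon | C1=CC(OC(C)=O)C[C@H](O[C@H]2C)[C@@]1(O2)CO[Si](C)(C)C(C)(C)C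
F4 | step 8 | (2R,3aS,4R,7S,7aR)-7a-(hydroxymethyl)-2-methyl-3a,4,7,7a-tetrahydro-1,3-benzodioxole-4,7-diyl dibenzoate | O=C(O[C@H]1C=C[C@@H](OC(=O)c3ccccc3)[C@H](O[C@H]2C)[C@@]1(O2)CO)c4ccccc4
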